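## Retrosynthetic overview

1. Lespeflorin B1 (2R,3R) comes from its 7,4'-bis(methoxymethyl) ether, and that from a C3 allyl ester; the C3–H is installed last by palladium-mediated deallylation–decarboxylation through the C3/C4 enediol.
2. The strategy rests on the acyloin inside ring C: the C4 aryl ketone on ring A next to the C3 carbinol. C4 is read as the acyl anion of a ring A salicylaldehyde carbon, so the C3–C4 bond is cut back to an aldehyde and a C3 keto group.
3. A chiral triazolium carbene benzoin closes ring C, the only ring formed (rings A and B are bought), while the base-labile C2 centre of the racemic aryloxy α-keto ester is resolved dynamically.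
4. The keto ester comes from oxidation of the α-hydroxy ester, whose O1–C2 bond is made by phenoxide opening of the ring B Darzens glycidate with the ring A salicylaldehyde.
5. Both aldehydes come from 5-bromo-2,4-dihydroxybenzaldehyde and 3-bromo-4-hydroxybenzaldehyde by methoxymethyl protection and Stille prenylation.

Key step: step 8

Assumption: intermediates 9 to 12 are racemic (9 to 11 also diastereomer mixtures) and are written without stereodescriptors, because one centre is oxidised in step 7 and the other equilibrates in step 8.

Assumption: the sense of induction of the aminoindanol-derived triazolium salt cannot be predicted with certainty; the antipode that delivers the (2R) series is used, both antipodes being accessible from cis-1-amino-2-indanol.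

## Route

Step 1
Reactants: 1 5-bromo-2,4-dihydroxybenzaldehyde
Product: 2 5-bromo-2-hydroxy-4-(methoxymethoxy)benzaldehyde
Conditions: MOMCl (1.05 equiv), K2CO3, acetone, 0 °C to rt
Reagents that add atoms: chloromethyl methyl ether, COCCl
Why: Williamson-type O-alkylation in which the unchelated, more acidic 4-hydroxyl (para to the formyl group) reacts, while the 2-hydroxyl is held in a hydrogen bond to the aldehyde and should stay free with one equivalent of reagent.

Step 2
Reactants: 2 5-bromo-2-hydroxy-4-(methoxymethoxy)benzaldehyde; 3 tributyl(3-methylbut-2-enyl)stannane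
Product: 4 2-hydroxy-4-(methoxymethoxy)-5-(3-methylbut-2-enyl)benzaldehyde
Conditions: Pd(PPh3)4 (5 mol %), DMF, 100 °C, argon
Reagents that add atoms: none
Why: Stille coupling in which zerovalent palladium inserts into the aryl bromide, the prenyl group is transferred from tin and reductive elimination at the unsubstituted allyl terminus should give the linear prenyl arene; the chelated phenol and the aldehyde tolerate the neutral conditions.

Step 3
Reactants: 5 3-bromo-4-hydroxybenzaldehyde
Product: 6 3-bromo-4-(methoxymethoxy)benzaldehyde
Conditions: MOMCl (1.2 equiv), K2CO3, acetone, 0 °C to rt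
Reagents that add atoms: chloromethyl methyl ether, COCCl
Why: Williamson-type O-alkylation of the only phenol, giving the methoxymethyl acetal.

Step 4
Reactants: 6 3-bromo-4-(methoxymethoxy)benzaldehyde; 3 tributyl(3-methylbut-2-enyl)stannane
Product: 7 4-(methoxymethoxy)-3-(3-methylbut-2-enyl)benzaldehyde
Conditions: Pd(PPh3)4 (5 mol %), DMF, 100 °C, argon
Reagents that add atoms: none
Why: Stille coupling as in step 2, with the aryl bromide activated by the para formyl group and the prenyl group expected to be delivered through its unsubstituted terminus.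

Step 5
Reactants: 7 4-(methoxymethoxy)-3-(3-methylbut-2-enyl)benzaldehyde; 8 allyl chloroacetate
Product: 10 allyl 3-[4-(methoxymethoxy)-3-(3-methylbut-2-enyl)phenyl]oxirane-2-carboxylate (racemic; mainly trans), via chlorohydrin alkoxide 9 (not isolated)
Conditions: t-BuOK (1.1 equiv), THF, −20 °C to rt
Reagents that add atoms: none
Why: Darzens condensation in which the potassium enolate of 8 adds to the aldehyde and the alkoxide displaces chloride to close the epoxide; the trans/cis ratio does not matter because one centre is oxidised in step 7 and the other equilibrates in step 8.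

Step 6
Reactants: 10 allyl 3-aryloxirane-2-carboxylate (ring B glycidate); 4 2-hydroxy-4-(methoxymethoxy)-5-(3-methylbut-2-enyl)benzaldehyde
Product: 11 allyl 3-[2-formyl-5-(methoxymethoxy)-4-(3-methylbut-2-enyl)phenoxy]-2-hydroxy-3-[4-(methoxymethoxy)-3-(3-methylbut-2-enyl)phenyl]propanoate (racemic)
Conditions: Cs2CO3 (0.2 equiv), DMF, 60 °C
Reagents that add atoms: none
Why: Nucleophilic epoxide opening in which the cesium phenoxide of 4 attacks the glycidate at its benzylic carbon, which is activated by the para-alkoxyaryl group and remote from the ester (the usual regiochemistry of 3-aryl glycidic esters with thiols, azide and phenols); the alkoxide is reprotonated by further phenol so catalytic base suffices, and the relative configuration formed is irrelevant.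

Step 7
Reactants: 11 allyl 3-(2-formylaryloxy)-2-hydroxy-3-arylpropanoate
Product: 12 allyl 3-[2-formyl-5-(methoxymethoxy)-4-(3-methylbut-2-enyl)phenoxy]-3-[4-(methoxymethoxy)-3-(3-methylbut-2-enyl)phenyl]-2-oxopropanoate (racemic; may contain its enol)
Conditions: Dess–Martin periodinane (1.3 equiv), CH2Cl2, 0 °C to rt; used without delay
Reagents that add atoms: none
Why: Dess–Martin oxidation of the secondary α-hydroxy ester to the α-keto ester under non-basic conditions, which leave the aryl aldehyde, the prenyl alkenes and the acetals untouched and do not trigger aldol chemistry of the acidic benzylic C–H.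

Step 8
Reactants: 12 allyl 3-(2-formylaryloxy)-3-aryl-2-oxopropanoate (racemic)
Product: 13 allyl (2R,3R)-3-hydroxy-7-(methoxymethoxy)-2-[4-(methoxymethoxy)-3-(3-methylbut-2-enyl)phenyl]-6-(3-methylbut-2-enyl)-4-oxochromane-3-carboxylate
Conditions: cis-2-(pentafluorophenyl)-4,5a,6,10b-tetrahydroindeno[2,1-b][1,2,4]triazolo[4,3-d][1,4]oxazin-2-ium tetrafluoroborate (15 mol %, the enantiomer that delivers the (2R) series), i-Pr2NEt (20 mol %), 4 Å MS, toluene, 0 °C to rt, argon
Reagents that add atoms: none
Why: Proposed new method: the carbene freed from the triazolium salt adds to the ring A aldehyde of 12 to give the Breslow intermediate, whose nucleophilic carbon (the future C4) attacks the keto carbon (the future C3); proton transfer and release of the carbene leave the tertiary α-ketol. The closest known reaction types are the carbene-catalysed intramolecular crossed benzoin of 2-(2-oxoalkoxy)benzaldehydes to 3-hydroxychroman-4-ones and the dynamic kinetic cross-benzoin of β-stereogenic α-keto esters, which have not been merged on one substrate. Ring C closes in the 6-exo-trig mode. C3 is set by the catalyst: the hydrogen bond from the Breslow enol OH to the ketone oxygen holds the new C3–O bond near the plane of ring A (pseudo-equatorial hydroxyl, axial ester) and the indane wall of the triazolium leaves one ketone face open; C2 is set by dynamic kinetic resolution, since the C2–H flanked by the keto group, ring B and the aryloxy oxygen exchanges rapidly through the enol under the amine base and only the enantiomer that places ring B pseudo-equatorial, trans to the hydroxyl, should cyclise quickly. The step needs the carbene to form the acyl anion only at the aldehyde and to attack the ketone and not the ester, which the substrate secures because the keto ester has no formyl hydrogen, is the more electrophilic carbonyl and sits at the six-ring distance (the ester would need 7-exo closure). It also needs face control and relative control together, because C3 is erased in step 9 and only C2 carries the configuration forward, and it must outrun the reversible 5-exo aldol of the C2 enol onto the aldehyde, which the weak base, low temperature and non-polar solvent are chosen to hold back.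

Step 9
Reactants: 13 allyl (2R,3R)-3-hydroxy-4-oxoflavan-3-carboxylate, bis(methoxymethyl) ether
Product: 16 (2R,3R)-3-hydroxy-7-(methoxymethoxy)-2-[4-(methoxymethoxy)-3-(3-methylbut-2-enyl)phenyl]-6-(3-methylbut-2-enyl)chroman-4-one, via carboxylic acid 14 (not isolated), via enediol 15 (not isolated)
Conditions: Pd(PPh3)4 (5 mol %), HCO2H (2 equiv), Et3N (2.5 equiv), degassed THF, rt, argon
Reagents that add atoms: none
Why: Tsuji decarboxylation–hydrogenolysis of an allyl β-keto ester, in which zerovalent palladium ionises the allyl ester, formate reduces the allyl palladium species to propene and the α-hydroxy β-keto acid (axial carboxyl aligned with the C4 carbonyl) loses CO2 to the 3,4-enediol; ketonisation toward the aryl ketone conjugated with ring A, with axial protonation at C3 anti to H2, should give the diequatorial trans acyloin, which is also the thermodynamic isomer, while C2 is untouched.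

Step 10
Reactants: 16 (2R,3R)-dihydroflavonol 7,4'-bis(methoxymethyl) ether
Product: 17 lespeflorin B1, (2R,3R)-3,7-dihydroxy-2-[4-hydroxy-3-(3-methylbut-2-enyl)phenyl]-6-(3-methylbut-2-enyl)chroman-4-one
Conditions: HCl (ca. 1.5 M, from conc. HCl) in MeOH, 45 °C, monitored and stopped at full conversion
Reagents that add atoms: none
Why: Acid-catalysed methanolysis of the two aryl methoxymethyl acetals, conditions under which the trans acyloin does not epimerise and, on short exposure, the prenyl groups should not cyclise onto the freed phenols.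

## Compound list

1 | 5-bromo-2,4-dihydroxybenzaldehyde | O=Cc1cc(Br)c(O)cc1O | starting material
2 | 5-bromo-2-hydroxy-4-(methoxymethoxy)benzaldehyde | O=Cc1cc(Br)c(OCOC)cc1O | intermediate
3 | tributyl(3-methylbut-2-enyl)stannane | CCCC[Sn](CCCC)(CCCC)CC=C(C)C | starting material
4 | 2-hydroxy-4-(methoxymethoxy)-5-(3-methylbut-2-enyl)benzaldehyde | O=Cc1cc(CC=C(C)C)c(OCOC)cc1O | intermediate
5 | 3-bromo-4-hydroxybenzaldehyde | O=Cc1ccc(O)c(Br)c1 | starting material
6 | 3-bromo-4-(methoxymethoxy)benzaldehyde | O=Cc1ccc(OCOC)c(Br)c1 | intermediate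
7 | 4-(methoxymethoxy)-3-(3-methylbut-2-enyl)benzaldehyde | O=Cc1ccc(OCOC)c(CC=C(C)C)c1 | intermediate
8 | allyl chloroacetate | C=CCOC(=O)CCl | starting material
9 | allyl 2-chloro-3-hydroxy-3-[4-(methoxymethoxy)-3-(3-methylbut-2-enyl)phenyl]propanoate, potassium alkoxide | C=CCOC(=O)C(Cl)C([O-])c1ccc(OCOC)c(CC=C(C)C)c1.[K+] | intermediate (not isolated)
10 | allyl 3-[4-(methoxymethoxy)-3-(3-methylbut-2-enyl)phenyl]oxirane-2-carboxylate, racemic, mainly trans | C=CCOC(=O)C1OC1c1ccc(OCOC)c(CC=C(C)C)c1 | intermediate
11 | allyl 3-[2-formyl-5-(methoxymethoxy)-4-(3-methylbut-2-enyl)phenoxy]-2-hydroxy-3-[4-(methoxymethoxy)-3-(3-methylbut-2-enyl)phenyl]propanoate, racemic | C=CCOC(=O)C(O)C(Oc1cc(OCOC)c(CC=C(C)C)cc1C=O)c1ccc(OCOC)c(CC=C(C)C)c1 | intermediate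
12 | allyl 3-[2-formyl-5-(methoxymethoxy)-4-(3-methylbut-2-enyl)phenoxy]-3-[4-(methoxymethoxy)-3-(3-methylbut-2-enyl)phenyl]-2-oxopropanoate, racemic | C=CCOC(=O)C(=O)C(Oc1cc(OCOC)c(CC=C(C)C)cc1C=O)c1ccc(OCOC)c(CC=C(C)C)c1 | intermediate
13 | allyl (2R,3R)-3-hydroxy-7-(methoxymethoxy)-2-[4-(methoxymethoxy)-3-(3-methylbut-2-enyl)phenyl]-6-(3-methylbut-2-enyl)-4-oxochromane-3-carboxylate (aryl and hydroxyl trans) | CC(C)=CCc1cc([C@H]2Oc3cc(OCOC)c(CC=C(C)C)cc3C(=O)[C@@]2(O)C(=O)OCC=C)ccc1OCOC | intermediate
14 | (2R,3R)-3-hydroxy-7-(methoxymethoxy)-2-[4-(methoxymethoxy)-3-(3-methylbut-2-enyl)phenyl]-6-(3-methylbut-2-enyl)-4-oxochromane-3-carboxylic acid, formed as its triethylammonium salt | CC(C)=CCc1cc([C@H]2Oc3cc(OCOC)c(CC=C(C)C)cc3C(=O)[C@@]2(O)C(=O)O)ccc1OCOC | intermediate (not isolated)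
15 | (2R)-7-(methoxymethoxy)-2-[4-(methoxymethoxy)-3-(3-methylbut-2-enyl)phenyl]-6-(3-methylbut-2-enyl)-2H-chromene-3,4-diol | CC(C)=CCc1cc([C@H]2Oc3cc(OCOC)c(CC=C(C)C)cc3C(O)=C2O)ccc1OCOC | intermediate (not isolated)
16 | (2R,3R)-3-hydroxy-7-(methoxymethoxy)-2-[4-(methoxymethoxy)-3-(3-methylbut-2-enyl)phenyl]-6-(3-methylbut-2-enyl)chroman-4-one | CC(C)=CCc1cc([C@H]2Oc3cc(OCOC)c(CC=C(C)C)cc3C(=O)[C@@H]2O)ccc1OCOC | intermediate
17 | lespeflorin B1, (2R,3R)-3,7-dihydroxy-2-[4-hydroxy-3-(3-methylbut-2-enyl)phenyl]-6-(3-methylbut-2-enyl)chroman-4-one | CC(C)=CCc1cc([C@H]2Oc3cc(O)c(CC=C(C)C)cc3C(=O)[C@@H]2O)ccc1O | target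

## Step count and risks

Total step count: 10. Longest linear sequence: 8 steps (steps 3, 4, 5, 6, 7, 8, 9, 10, from 5).

**Steps most likely to fail**

1. Step 8 (proposed new method).
   - What may go wrong: the C2 enol may add to the neighbouring aldehyde (5-exo aldol of the Rap–Stoermer type) faster than the carbene engages it. Ring closure faster than C2 epimerisation, or weak face selection at the ketone, would erode the enantiomeric purity at C2.
   - Fallback (known chemistry): the chalcone epoxide route, which sets out from aldehyde 7 and comes back to the route at target 17. Purchased 1-(5-bromo-2,4-dihydroxyphenyl)ethanone F1 would be converted with NaH and MOMCl in DMF into 1-[5-bromo-2,4-bis(methoxymethoxy)phenyl]ethanone F2. Stille coupling of F2 with 3 would give 1-[2,4-bis(methoxymethoxy)-5-(3-methylbut-2-enyl)phenyl]ethanone F3. Claisen–Schmidt condensation of F3 with 7 (KOH, EtOH) would give the (E)-chalcone F4. Juliá–Colonna epoxidation (poly-L-leucine, urea–hydrogen peroxide, DBU, THF), whose nucleophilic peroxide leaves the prenyl alkenes alone, should give the (2R,3S)-epoxy ketone F5. Warm HCl in MeOH would then remove the three acetals and let the freed 2'-hydroxyl open the epoxide at the benzylic carbon with inversion, giving 17 directly.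

2. Step 9.
   - What may go wrong: air oxidation of the enediol toward the flavonol, C-allylation of the enediol by the allyl palladium species, ketonisation toward the C3 ketone, or loss of C2 configuration by base-induced ring opening of the product.
   - Fallback: it sets out from 13 and comes back at 17. The tertiary hydroxyl of 13 would be silylated (TMSCl, imidazole, DMF) to the trimethylsilyl ether F6. Pd(PPh3)4 and morpholine in THF would then cleave the allyl ester; the acid decarboxylates to a mono-enol that can ketonise only to the C4 ketone and is no longer an oxidisable enediol. This should give the 3-O-trimethylsilyl trans-flavanone F7. The conditions of step 10 would remove the silyl group and both methoxymethyl groups to give 17.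

3. Step 6.
   - What may go wrong: sluggish attack of the chelated, weakly nucleophilic phenoxide; competing C-alkylation at the electron-rich ring A carbon between the two oxygens; base-induced decomposition of the glycidate before it is opened.
   - Fallback: it sets out from 7 and comes back at 12, forming the ether at the keto ester oxidation level. Allyl dichloroacetate F8 would be made from dichloroacetic acid and allyl alcohol (TsOH, toluene, Dean–Stark). Its Darzens condensation with 7 (t-BuOK, THF, −20 °C) would give the α-chloroglycidic ester F9, which rearranges on warming by chloride shift to allyl 3-chloro-3-aryl-2-oxopropanoate F10. Williamson etherification of phenol 4 with F10 (K2CO3, acetone, 0 °C to rt) would give 12 directly, bypassing 10 and 11.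

## Further compounds

F1 | step 8 | 1-(5-bromo-2,4-dihydroxyphenyl)ethanone (purchased) | CC(=O)c1cc(Br)c(O)cc1O
F2 | step 8 | 1-[5-bromo-2,4-bis(methoxymethoxy)phenyl]ethanone | CC(=O)c1cc(Br)c(OCOC)cc1OCOC
F3 | step 8 | 1-[2,4-bis(methoxymethoxy)-5-(3-methylbut-2-enyl)phenyl]ethanone | CC(=O)c1cc(CC=C(C)C)c(OCOC)cc1OCOC
F4 | step 8 | (E)-1-[2,4-bis(methoxymethoxy)-5-(3-methylbut-2-enyl)phenyl]-3-[4-(methoxymethoxy)-3-(3-methylbut-2-enyl)phenyl]prop-2-en-1-one | O=C(/C=C/c1ccc(OCOC)c(CC=C(C)C)c1)c1cc(CC=C(C)C)c(OCOC)cc1OCOC
F5 | step 8 | [2,4-bis(methoxymethoxy)-5-(3-methylbut-2-enyl)phenyl]{(2R,3S)-3-[4-(methoxymethoxy)-3-(3-methylbut-2-enyl)phenyl]oxiran-2-yl}methanone | O=C(c1cc(CC=C(C)C)c(OCOC)cc1OCOC)[C@@H]1O[C@H]1c1ccc(OCOC)c(CC=C(C)C)c1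
F6 | step 9 | allyl (2R,3R)-7-(methoxymethoxy)-2-[4-(methoxymethoxy)-3-(3-methylbut-2-enyl)phenyl]-6-(3-methylbut-2-enyl)-4-oxo-3-(trimethylsilyloxy)chromane-3-carboxylate | CC(C)=CCc1cc([C@H]2Oc3cc(OCOC)c(CC=C(C)C)cc3C(=O)[C@@]2(O[Si](C)(C)C)C(=O)OCC=C)ccc1OCOC
F7 | step 9 | (2R,3R)-7-(methoxymethoxy)-2-[4-(methoxymethoxy)-3-(3-methylbut-2-enyl)phenyl]-6-(3-methylbut-2-enyl)-3-(trimethylsilyloxy)chroman-4-one | CC(C)=CCc1cc([C@H]2Oc3cc(OCOC)c(CC=C(C)C)cc3C(=O)[C@@H]2O[Si](C)(C)C)ccc1OCOC
F8 | step 6 | allyl dichloroacetate | C=CCOC(=O)C(Cl)Cl
F9 | step 6 | allyl 2-chloro-3-[4-(methoxymethoxy)-3-(3-methylbut-2-enyl)phenyl]oxirane-2-carboxylate, racemic | C=CCOC(=O)C1(Cl)OC1c1ccc(OCOC)c(CC=C(C)C)c1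
F10 | step 6 | allyl 3-chloro-3-[4-(methoxymethoxy)-3-(3-methylbut-2-enyl)phenyl]-2-oxopropanoate, racemic | C=CCOC(=O)C(=O)C(Cl)c1ccc(OCOC)c(CC=C(C)C)c1
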